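**Plan**

- Feature used: in ring A the ketone-bearing carbon C6 lies between the hydroxylated carbons C5 and C7, and C8a carries the pyran oxygen O1. Ring A is therefore an acylphloroglucinol, the folded and aromatised form of a linear 3,5,7-triketo ester.
- Retrosynthetic cuts: pyran bonds C4–C4a and O1–C2 (back to an aryl propargyl ether and chloroalkyne 2); ring A bond C6–C5/C7 (intramolecular Claisen acylation); the bond from C6 to the ketone carbon (acylation of a triketide trianion); on ring B the side-chain Cα–Cβ bond, the O–CH3 bond and the aryl–prenyl bond.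
- Forward order: ring B is bought as 1, prenylated by a Claisen shift, methylated and homologated to amide 10. Amide 10 is joined to the trianion of 11 to give open-chain 13. Ring A closes in step 10, the pyran ring closes last (steps 11–12), then the chromene alkene is saturated and the acetal removed.
- Stereochemistry: the target has no stereocentre and no stereogenic alkene; the E-alkene of 8 is saturated in step 7.

Key step: step 10

Remark: target ring atoms follow chroman numbering (O1, C2 … C8a); chain atoms of 13 run from the ester carbon C1 to the benzylic carbon C9; primed locants refer to the phloroglucinol ring of 15 and 16, with C1' bearing the ketone.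

**Route**

Step 1
Reactants: 1 3,4-dihydroxybenzaldehyde; 2 3-chloro-3-methylbut-1-yne
Product: 3 3-hydroxy-4-[(2-methylbut-3-yn-2-yl)oxy]benzaldehyde
Conditions: 2 (1.5 equiv), K2CO3 (1.1 equiv), KI (0.2 equiv), CuI (2 mol %), DMF, 50 °C, N2
Reagents that add atoms: none
Why: Williamson-type O-alkylation in which one equivalent of carbonate ionises only the 4-OH, the more acidic phenol because it is para to the formyl group, and this phenoxide captures the tertiary propargylic electrophile generated from 2 under iodide and copper catalysis, leaving the 3-OH free.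

Step 2
Reactants: 3 3-hydroxy-4-[(2-methylbut-3-yn-2-yl)oxy]benzaldehyde
Product: 4 3-(methoxymethoxy)-4-[(2-methylbut-3-yn-2-yl)oxy]benzaldehyde
Conditions: MOMCl, iPr2NEt, CH2Cl2, 0 °C → rt
Reagents that add atoms: chloromethyl methyl ether (MOMCl), COCCl
Why: Standard methoxymethyl ether formation on the remaining phenol (base-mediated alkylation with an α-chloro ether), giving an acetal that tolerates the basic, reductive and thermal steps that follow.

Step 3
Reactants: 4 3-(methoxymethoxy)-4-[(2-methylbut-3-yn-2-yl)oxy]benzaldehyde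
Product: 5 3-(methoxymethoxy)-4-[(2-methylbut-3-en-2-yl)oxy]benzaldehyde
Conditions: H2 (1 atm), Pd/CaCO3 poisoned with Pb(OAc)2, quinoline, EtOAc, rt, stopped after one equivalent of H2
Reagents that add atoms: none
Why: Lindlar semi-hydrogenation should stop the terminal alkyne at the alkene on the poisoned catalyst and leave the aryl aldehyde and the acetal untouched, giving the 1,1-dimethylallyl ether needed for the rearrangement.

Step 4
Reactants: 5 3-(methoxymethoxy)-4-[(2-methylbut-3-en-2-yl)oxy]benzaldehyde
Product: 6 4-hydroxy-3-(methoxymethoxy)-5-(3-methylbut-2-en-1-yl)benzaldehyde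
Conditions: PhNEt2, 130 °C
Reagents that add atoms: none
Why: Aromatic Claisen rearrangement in which the [3,3] shift delivers the allyl unit with inversion to C5, the only ortho position bearing hydrogen, so the 1,1-dimethylallyl ether emerges as a linear prenyl group and tautomerisation restores the 4-OH.

Step 5
Reactants: 6 4-hydroxy-3-(methoxymethoxy)-5-(3-methylbut-2-en-1-yl)benzaldehyde
Product: 7 4-methoxy-3-(methoxymethoxy)-5-(3-methylbut-2-en-1-yl)benzaldehyde
Conditions: MeI, K2CO3, DMF, rt
Reagents that add atoms: iodomethane, CI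
Why: Williamson methylation of the only free phenol, whose acidity (para formyl group) allows mild carbonate conditions despite the two ortho substituents.

Step 6
Reactants: 7 4-methoxy-3-(methoxymethoxy)-5-(3-methylbut-2-en-1-yl)benzaldehyde
Product: 8 methyl (E)-3-[4-methoxy-3-(methoxymethoxy)-5-(3-methylbut-2-en-1-yl)phenyl]prop-2-enoate
Conditions: Ph3P=CHCO2Me, toluene, 80 °C
Reagents that add atoms: methyl (triphenylphosphoranylidene)acetate, COC(=O)C=P(c1ccccc1)(c1ccccc1)c1ccccc1
Why: Wittig olefination with a stabilised ylide should give the cinnamate with the usual E geometry, which is of no consequence because the alkene is saturated in the next step.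

Step 7
Reactants: 8 methyl (E)-3-[4-methoxy-3-(methoxymethoxy)-5-(3-methylbut-2-en-1-yl)phenyl]prop-2-enoate
Product: 9 methyl 3-[4-methoxy-3-(methoxymethoxy)-5-(3-methylbut-2-en-1-yl)phenyl]propanoate
Conditions: Mg turnings (excess), MeOH, 0 °C → rt; aq NH4Cl
Reagents that add atoms: none
Why: Dissolving-metal conjugate reduction in which Mg in MeOH transfers electrons only to the aryl-conjugated enoate, so the cinnamate alkene is saturated while the isolated trisubstituted prenyl alkene and the acetal stay inert.

Step 8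
Reactants: 9 methyl 3-[4-methoxy-3-(methoxymethoxy)-5-(3-methylbut-2-en-1-yl)phenyl]propanoate
Product: 10 N-methoxy-N-methyl-3-[4-methoxy-3-(methoxymethoxy)-5-(3-methylbut-2-en-1-yl)phenyl]propanamide
Conditions: MeNH(OMe)·HCl (1.5 equiv), iPrMgCl (3.0 equiv), THF, −20 → 0 °C
Reagents that add atoms: N,O-dimethylhydroxylamine hydrochloride, CNOC.Cl
Why: Ester aminolysis by the chloromagnesium amide of N,O-dimethylhydroxylamine (Weinreb amide formation), chosen because this amide acylates carbanions through a stable chelate and resists α-deprotonation better than the ester.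

Step 9
Reactants: 10 N-methoxy-N-methyl-3-[4-methoxy-3-(methoxymethoxy)-5-(3-methylbut-2-en-1-yl)phenyl]propanamide; 11 methyl 3,5-dioxohexanoate
Product: 13 methyl 9-[4-methoxy-3-(methoxymethoxy)-5-(3-methylbut-2-en-1-yl)phenyl]-3,5,7-trioxononanoate, via trilithium trienolate 12 (not isolated)
Conditions: 11 (1.5 equiv), LiN(iPr)2 (4.6 equiv), THF, −78 → 0 °C; then 10 (1.0 equiv), −78 → −10 °C; aq NH4Cl; crude 13 taken on without chromatography
Reagents that add atoms: none
Why: Claisen-type C-acylation of a polyanion in which three equivalents of amide base convert 11 into trienolate 12, whose terminal, last-formed carbanion is the most nucleophilic site and adds to the N-methoxy-N-methylamide to give a chelated tetrahedral adduct that neither over-adds nor quenches further trianion and releases the C7 ketone only on work-up.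

Step 10
Reactants: 13 methyl 9-[4-methoxy-3-(methoxymethoxy)-5-(3-methylbut-2-en-1-yl)phenyl]-3,5,7-trioxononanoate
Product: 15 1-(2,4,6-trihydroxyphenyl)-3-[4-methoxy-3-(methoxymethoxy)-5-(3-methylbut-2-en-1-yl)phenyl]propan-1-one, via 2-acylcyclohexane-1,3,5-trione 14 (not isolated)
Conditions: Mg(OMe)2 (4 equiv), MeOH, 25 → 60 °C; then 0 °C, 1 M HCl to pH 4
Reagents that add atoms: none
Why: Mg(OMe)2 converts 13 into its magnesium polyenolate, in which the C5–C7 β-diketone is enolised so that C6 is the nucleophilic carbon and neither flanking ketone is electrophilic; C6 adds to the ester carbonyl C1, methoxide is expelled, and the cyclic triketone 14 enolises to the aromatic triol 15, so the C6–C1 bond forms and ring A closes. The closest known reaction type is the biomimetic Claisen (Dieckmann-type) cyclisation of 3,5,7-triketo esters to acylphloroglucinols. Ring A closes in the 6-exo-trig mode, the only ring size open to C6 as the nucleophile, and no stereocentre is created. The selectivity needed is Claisen mode over the aldol mode (C2 onto the C7 ketone, leading to a resorcylate) and over lactonisation to a 4-hydroxy-2-pyrone. It should be secured by the anhydrous methoxide medium, which keeps the ester as an acylating group instead of saponifying it to an inert carboxylate, by the chelated enolate that masks C7, and by the reversibility of pyrone formation in methanolic methoxide, while aromatisation makes the C-acylation irreversible.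

Step 11
Reactants: 15 1-(2,4,6-trihydroxyphenyl)-3-[4-methoxy-3-(methoxymethoxy)-5-(3-methylbut-2-en-1-yl)phenyl]propan-1-one; 2 3-chloro-3-methylbut-1-yne
Product: 16 1-{2,6-dihydroxy-4-[(2-methylbut-3-yn-2-yl)oxy]phenyl}-3-[4-methoxy-3-(methoxymethoxy)-5-(3-methylbut-2-en-1-yl)phenyl]propan-1-one
Conditions: 2 (2 equiv), K2CO3 (1.2 equiv), KI (0.2 equiv), CuI (2 mol %), acetone, 50 °C, N2
Reagents that add atoms: none
Why: Williamson-type O-alkylation in which the 4'-OH, para to the acyl group, is the most acidic phenol of 15 and is not held in a hydrogen bond to the ketone, so limiting carbonate should direct the propargylic electrophile from 2 to this oxygen.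

Step 12
Reactants: 16 1-{2,6-dihydroxy-4-[(2-methylbut-3-yn-2-yl)oxy]phenyl}-3-[4-methoxy-3-(methoxymethoxy)-5-(3-methylbut-2-en-1-yl)phenyl]propan-1-one
Product: 18 1-(5,7-dihydroxy-2,2-dimethyl-2H-chromen-6-yl)-3-[4-methoxy-3-(methoxymethoxy)-5-(3-methylbut-2-en-1-yl)phenyl]propan-1-one, via ortho-allenylphenol 17 (not isolated)
Conditions: xylenes, 135 °C
Reagents that add atoms: none
Why: Aryl propargyl ether Claisen rearrangement in which the [3,3] shift to either of the two equivalent ortho carbons and enolisation give allenylphenol 17, which closes the pyran ring by a 1,5-hydrogen shift and oxa-6π electrocyclisation; because ring A of 16 is symmetric, only the chromene with its oxygen para to the ketone can form.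

Step 13
Reactants: 18 1-(5,7-dihydroxy-2,2-dimethyl-2H-chromen-6-yl)-3-[4-methoxy-3-(methoxymethoxy)-5-(3-methylbut-2-en-1-yl)phenyl]propan-1-one
Product: 19 1-(5,7-dihydroxy-2,2-dimethyl-3,4-dihydro-2H-chromen-6-yl)-3-[4-methoxy-3-(methoxymethoxy)-5-(3-methylbut-2-en-1-yl)phenyl]propan-1-one
Conditions: H2 (1 atm), RhCl(PPh3)3 (10 mol %), toluene–EtOH (1:1), 25 °C
Reagents that add atoms: none
Why: Homogeneous hydrogenation with RhCl(PPh3)3, a catalyst that saturates cis-disubstituted, aryl-conjugated alkenes far faster than trisubstituted ones, so the chromene alkene should be reduced while the prenyl group remains.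

Step 14
Reactants: 19 1-(5,7-dihydroxy-2,2-dimethyl-3,4-dihydro-2H-chromen-6-yl)-3-[4-methoxy-3-(methoxymethoxy)-5-(3-methylbut-2-en-1-yl)phenyl]propan-1-one
Product: 20 1-(5,7-dihydroxy-2,2-dimethyl-3,4-dihydro-2H-chromen-6-yl)-3-[3-hydroxy-4-methoxy-5-(3-methylbut-2-en-1-yl)phenyl]propan-1-one
Conditions: 3 M aq HCl, MeOH, 45 °C
Reagents that add atoms: none
Why: Acid-catalysed acetal exchange with methanol removes the methoxymethyl group; the ring B prenyl group has only a methoxy neighbour and so cannot cyclise onto a phenol, and the chroman ether and the ketone are stable to dilute acid.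

**Compound list**

1 | 3,4-dihydroxybenzaldehyde | O=Cc1ccc(O)c(O)c1 | starting material
2 | 3-chloro-3-methylbut-1-yne | C#CC(C)(C)Cl | starting material
3 | 3-hydroxy-4-[(2-methylbut-3-yn-2-yl)oxy]benzaldehyde | O=Cc1ccc(OC(C)(C)C#C)c(O)c1 | intermediate
4 | 3-(methoxymethoxy)-4-[(2-methylbut-3-yn-2-yl)oxy]benzaldehyde | O=Cc1ccc(OC(C)(C)C#C)c(OCOC)c1 | intermediate
5 | 3-(methoxymethoxy)-4-[(2-methylbut-3-en-2-yl)oxy]benzaldehyde | O=Cc1ccc(OC(C)(C)C=C)c(OCOC)c1 | intermediate
6 | 4-hydroxy-3-(methoxymethoxy)-5-(3-methylbut-2-en-1-yl)benzaldehyde | O=Cc1cc(OCOC)c(O)c(CC=C(C)C)c1 | intermediate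
7 | 4-methoxy-3-(methoxymethoxy)-5-(3-methylbut-2-en-1-yl)benzaldehyde | O=Cc1cc(OCOC)c(OC)c(CC=C(C)C)c1 | intermediate
8 | methyl (E)-3-[4-methoxy-3-(methoxymethoxy)-5-(3-methylbut-2-en-1-yl)phenyl]prop-2-enoate | COC(=O)/C=C/c1cc(OCOC)c(OC)c(CC=C(C)C)c1 | intermediate
9 | methyl 3-[4-methoxy-3-(methoxymethoxy)-5-(3-methylbut-2-en-1-yl)phenyl]propanoate | COC(=O)CCc1cc(OCOC)c(OC)c(CC=C(C)C)c1 | intermediate
10 | N-methoxy-N-methyl-3-[4-methoxy-3-(methoxymethoxy)-5-(3-methylbut-2-en-1-yl)phenyl]propanamide | CON(C)C(=O)CCc1cc(OCOC)c(OC)c(CC=C(C)C)c1 | intermediate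
11 | methyl 3,5-dioxohexanoate | COC(=O)CC(=O)CC(C)=O | starting material
12 | trilithium trienolate (trianion) of methyl 3,5-dioxohexanoate | COC([O-])=CC([O-])=CC([O-])=C.[Li+].[Li+].[Li+] | intermediate
13 | methyl 9-[4-methoxy-3-(methoxymethoxy)-5-(3-methylbut-2-en-1-yl)phenyl]-3,5,7-trioxononanoate | COC(=O)CC(=O)CC(=O)CC(=O)CCc1cc(OCOC)c(OC)c(CC=C(C)C)c1 | intermediate
14 | 2-{3-[4-methoxy-3-(methoxymethoxy)-5-(3-methylbut-2-en-1-yl)phenyl]propanoyl}cyclohexane-1,3,5-trione | O=C1CC(=O)C(C(=O)CCc2cc(OCOC)c(OC)c(CC=C(C)C)c2)C(=O)C1 | intermediate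
15 | 1-(2,4,6-trihydroxyphenyl)-3-[4-methoxy-3-(methoxymethoxy)-5-(3-methylbut-2-en-1-yl)phenyl]propan-1-one | Oc1cc(O)c(C(=O)CCc2cc(OCOC)c(OC)c(CC=C(C)C)c2)c(O)c1 | intermediate
16 | 1-{2,6-dihydroxy-4-[(2-methylbut-3-yn-2-yl)oxy]phenyl}-3-[4-methoxy-3-(methoxymethoxy)-5-(3-methylbut-2-en-1-yl)phenyl]propan-1-one | C#CC(C)(C)Oc1cc(O)c(C(=O)CCc2cc(OCOC)c(OC)c(CC=C(C)C)c2)c(O)c1 | intermediate
17 | 3-[4-methoxy-3-(methoxymethoxy)-5-(3-methylbut-2-en-1-yl)phenyl]-1-[2,4,6-trihydroxy-3-(3-methylbuta-1,2-dien-1-yl)phenyl]propan-1-one | CC(C)=C=Cc1c(O)cc(O)c(C(=O)CCc2cc(OCOC)c(OC)c(CC=C(C)C)c2)c1O | intermediate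
18 | 1-(5,7-dihydroxy-2,2-dimethyl-2H-chromen-6-yl)-3-[4-methoxy-3-(methoxymethoxy)-5-(3-methylbut-2-en-1-yl)phenyl]propan-1-one | COc1c(OCOC)cc(CCC(=O)c2c(O)cc3c(c2O)C=CC(C)(C)O3)cc1CC=C(C)C | intermediate
19 | 1-(5,7-dihydroxy-2,2-dimethyl-3,4-dihydro-2H-chromen-6-yl)-3-[4-methoxy-3-(methoxymethoxy)-5-(3-methylbut-2-en-1-yl)phenyl]propan-1-one | COc1c(OCOC)cc(CCC(=O)c2c(O)cc3c(c2O)CCC(C)(C)O3)cc1CC=C(C)C | intermediate
20 | 1-(5,7-dihydroxy-2,2-dimethyl-3,4-dihydro-2H-chromen-6-yl)-3-[3-hydroxy-4-methoxy-5-(3-methylbut-2-en-1-yl)phenyl]propan-1-one | COc1c(O)cc(CCC(=O)c2c(O)cc3c(c2O)CCC(C)(C)O3)cc1CC=C(C)C | target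

**Step count**

Total: 14 steps. Longest linear sequence: 14 steps (1 to 20); 2 and 11 are bought.

**Steps most likely to fail**

Step 9. Proton transfer between the trianion and the amide α-position, incomplete formation of the third carbanion, or premature cyclisation of the polyketone during work-up may erode the acylation. Fallback, setting out from 10 and returning at 13: the β-keto ester is carried masked as a pyrone, so only a dianion is needed. Commercial 4-hydroxy-6-methyl-2H-pyran-2-one would be doubly deprotonated (LiN(iPr)2, 2 equiv, THF, −78 °C) and acylated at its 6-methyl group by 10 to give 4-hydroxy-6-{4-[4-methoxy-3-(methoxymethoxy)-5-(3-methylbut-2-en-1-yl)phenyl]-2-oxobutyl}-2H-pyran-2-one F1. Mg(OMe)2 in MeOH would then open the lactone to the magnesium enolate of 13, where the route is rejoined and carried through step 10 in the same flask.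

Step 10. Cyclisation in the aldol mode, lactonisation, or retro-Claisen cleavage of the chain by methoxide may outrun the C-acylation. Fallback, setting out from 10 and returning at 15: the aryl ketone bond is made on a preformed ring by directed ortho-metalation. Benzene-1,3,5-triol would be converted (2-(trimethylsilyl)ethoxymethyl chloride, iPr2NEt, CH2Cl2) into 1,3,5-tris{[2-(trimethylsilyl)ethoxy]methoxy}benzene F2, which would be lithiated between two acetal oxygens (n-BuLi, THF, 0 °C) and acylated with 10 to give 3-[4-methoxy-3-(methoxymethoxy)-5-(3-methylbut-2-en-1-yl)phenyl]-1-(2,4,6-tris{[2-(trimethylsilyl)ethoxy]methoxy}phenyl)propan-1-one F3. Bu4NF (THF, 60 °C) should remove the three silylethoxymethyl groups while leaving the methoxymethyl ether and the prenyl group, giving 15.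

Step 13. Competing saturation of the trisubstituted side-chain alkene, or slow turnover at the hindered chromene alkene next to the quaternary carbon, may spoil the chemoselective hydrogenation. Fallback, setting out from 16 and returning at 20: the pyran ring is closed at the saturated level, so no chromene has to be reduced. Semi-hydrogenation of 16 (H2, Pd/CaCO3 poisoned with Pb(OAc)2, quinoline) would give 1-{2,6-dihydroxy-4-[(2-methylbut-3-en-2-yl)oxy]phenyl}-3-[4-methoxy-3-(methoxymethoxy)-5-(3-methylbut-2-en-1-yl)phenyl]propan-1-one F4. Aromatic Claisen rearrangement (toluene, 100 °C) would move the allyl unit to C3' as a prenyl group, giving 3-[4-methoxy-3-(methoxymethoxy)-5-(3-methylbut-2-en-1-yl)phenyl]-1-[2,4,6-trihydroxy-3-(3-methylbut-2-en-1-yl)phenyl]propan-1-one F5. HCl in MeOH at reflux would then add a flanking phenol across the ring A prenyl alkene and remove the methoxymethyl group in one operation, giving 20. Closure can take place at either phenol next to the prenyl group, so the isomer closed at the para oxygen would have to be separated from the ortho-closed one.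

**Further compounds**

F1 | step 9 | 4-hydroxy-6-{4-[4-methoxy-3-(methoxymethoxy)-5-(3-methylbut-2-en-1-yl)phenyl]-2-oxobutyl}-2H-pyran-2-one | O=C(CCc1cc(OCOC)c(OC)c(CC=C(C)C)c1)CC1=CC(O)=CC(=O)O1
F2 | step 10 | 1,3,5-tris{[2-(trimethylsilyl)ethoxy]methoxy}benzene | C[Si](C)(C)CCOCOc1cc(OCOCC[Si](C)(C)C)cc(OCOCC[Si](C)(C)C)c1
F3 | step 10 | 3-[4-methoxy-3-(methoxymethoxy)-5-(3-methylbut-2-en-1-yl)phenyl]-1-(2,4,6-tris{[2-(trimethylsilyl)ethoxy]methoxy}phenyl)propan-1-one | C[Si](C)(C)CCOCOc1cc(OCOCC[Si](C)(C)C)c(C(=O)CCc2cc(OCOC)c(OC)c(CC=C(C)C)c2)c(OCOCC[Si](C)(C)C)c1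
F4 | step 13 | 1-{2,6-dihydroxy-4-[(2-methylbut-3-en-2-yl)oxy]phenyl}-3-[4-methoxy-3-(methoxymethoxy)-5-(3-methylbut-2-en-1-yl)phenyl]propan-1-one | C=CC(C)(C)Oc1cc(O)c(C(=O)CCc2cc(OCOC)c(OC)c(CC=C(C)C)c2)c(O)c1
F5 | step 13 | 3-[4-methoxy-3-(methoxymethoxy)-5-(3-methylbut-2-en-1-yl)phenyl]-1-[2,4,6-trihydroxy-3-(3-methylbut-2-en-1-yl)phenyl]propan-1-one | CC(C)=CCc1c(O)cc(O)c(C(=O)CCc2cc(OCOC)c(OC)c(CC=C(C)C)c2)c1O
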